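**Retrosynthetic overview**
- Target ⇐ 4'-detosylation ⇐ O3/O7 sulfation (chelated 5-OH left free) ⇐ hydrogenolysis of 3,5,7-tri-O-benzyl-4'-O-tosylisorhamnetin.
- Key disconnection: the pyranone C ring is cut at O1–C8a and C4–C4a, giving 3,5-bis(benzyloxy)benzyne and the enolate of an α-benzyloxy β-keto ester.
- Feature used: O1 and C4 sit on adjacent A-ring carbons (C8a, C4a) and the ring is oxygenated at C5 and C7. A 3,5-dialkoxybenzyne gives this pattern when the O-nucleophile enters meta to the flanking alkoxy group and the carbanion next to that group is acylated.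
- Aryne precursor: 3,5-bis(benzyloxy)phenol, carbamate-directed ortho-silylation, then triflation. Keto ester: vanillic acid (tosylate, acid chloride) plus ethyl benzyloxyacetate by Claisen acylation.
- Ring order: A and B rings are purchased; the pyranone C ring is the only ring formed (step 7).

Key step: step 7

Assumption: the target has no stereogenic element, so no stereocontrol is needed; the sulfate monoesters are written as free acids (as in the target SMILES) and would be handled as potassium salts until a final brief acidification.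

**Step 1**
Reactants: 1 3,5-bis(benzyloxy)phenol
Product: 2 3,5-bis(benzyloxy)phenyl N-isopropylcarbamate
Conditions: i-PrNCO (1.5 equiv), Et3N (cat.), CH2Cl2, rt
Reagents that add atoms: isopropyl isocyanate, CC(C)N=C=O
Why: Base-catalysed addition of the phenol to the isocyanate (carbamoylation) should give the N-monoalkyl carbamate, which directs ortho-metalation and is later removable under mild base.

**Step 2**
Reactants: 2 3,5-bis(benzyloxy)phenyl N-isopropylcarbamate
Product: 6 3,5-bis(benzyloxy)-2-(trimethylsilyl)phenyl N-isopropylcarbamate, via N-TBS carbamate 3 (not isolated), via aryllithium 4 (not isolated), via N-TBS C-TMS carbamate 5 (not isolated)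
Conditions: TBSOTf, TMEDA, Et2O, 0 °C to rt; then n-BuLi, TMEDA, −78 °C; then TMSCl, −78 °C to rt; aq. NaHSO4 work-up
Reagents that add atoms: chlorotrimethylsilane, C[Si](C)(C)Cl
Why: Directed ortho-metalation: in situ N-silylation masks the N–H, the O-carbamate then steers n-BuLi/TMEDA to C2 (flanked by the carbamate and a benzyloxy group) in preference to C4 or the benzylic CH2 at −78 °C, TMSCl traps the aryllithium, and the N–Si bond is hydrolysed on acidic work-up.

**Step 3**
Reactants: 6 3,5-bis(benzyloxy)-2-(trimethylsilyl)phenyl N-isopropylcarbamate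
Product: 8 3,5-bis(benzyloxy)-2-(trimethylsilyl)phenyl trifluoromethanesulfonate, via silylphenol 7 (not isolated)
Conditions: DBU, Et2NH, MeCN, 40 °C; then PhNTf2, rt
Reagents that add atoms: N-phenylbis(trifluoromethanesulfonimide), O=S(=O)(N(c1ccccc1)S(=O)(=O)C(F)(F)F)C(F)(F)F
Why: E1cB cleavage of the N–H carbamate by DBU releases isopropyl isocyanate (trapped by Et2NH as the urea) and the phenoxide, which is triflated in the same flask by the mild triflyl donor without loss of the C–Si bond; this is the established carbamate route to o-silylaryl triflates.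

**Step 4**
Reactants: 9 vanillic acid
Product: 10 3-methoxy-4-(tosyloxy)benzoic acid
Conditions: TsCl (1.2 equiv), aq. NaOH, THF, 0 °C to rt; then HCl to pH 2
Reagents that add atoms: p-toluenesulfonyl chloride, Cc1ccc(cc1)S(=O)(=O)Cl
Why: Schotten–Baumann sulfonylation: the phenoxide is sulfonylated in aqueous base while any mixed anhydride formed at the carboxylate hydrolyses back, so acidification should give the tosyloxy acid.

**Step 5**
Reactants: 10 3-methoxy-4-(tosyloxy)benzoic acid
Product: 11 3-methoxy-4-(tosyloxy)benzoyl chloride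
Conditions: (COCl)2, DMF (cat.), CH2Cl2, 0 °C to rt
Reagents that add atoms: oxalyl chloride, O=C(Cl)C(=O)Cl
Why: Acid chloride formation through the Vilsmeier-type chloroiminium species; the aryl tosylate and the methyl ether are inert to these conditions.

**Step 6**
Reactants: 11 3-methoxy-4-(tosyloxy)benzoyl chloride; 12 ethyl benzyloxyacetate
Product: 15 ethyl 2-(benzyloxy)-3-[3-methoxy-4-(tosyloxy)phenyl]-3-oxopropanoate (racemic), via ester lithium enolate 13 (not isolated), via ketoester lithium enolate 14 (not isolated)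
Conditions: 12 (2.2 equiv), LiHMDS (2.2 equiv), THF, −78 °C; then 11 (1.0 equiv), −78 °C; 1 M HCl quench
Reagents that add atoms: none
Why: Crossed Claisen C-acylation of the lithium glycolate enolate by the aroyl chloride; the second equivalent of enolate deprotonates the more acidic β-keto ester as it forms and so prevents double acylation, the aryl tosylate is untouched at −78 °C, and the α-stereocentre is formed racemic and disappears on enolisation in step 7.

**Step 7**
Reactants: 8 3,5-bis(benzyloxy)-2-(trimethylsilyl)phenyl trifluoromethanesulfonate; 15 ethyl 2-(benzyloxy)-3-[3-methoxy-4-(tosyloxy)phenyl]-3-oxopropanoate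
Product: 19 3,5,7-tri-O-benzyl-4'-O-tosylisorhamnetin, via caesium enolate 16 (not isolated), via aryne 17 (not isolated), via aryl anion 18 (not isolated)
Conditions: 8 (1.5 equiv), CsF (4 equiv), THF, 65 °C, sealed tube
Reagents that add atoms: none
Why: Proposed new method: fluoride desilylates 8 with loss of triflate to give aryne 17 and, together with the ethoxide released later, deprotonates 15 to the caesium-bridged U-shaped enolate 16; the enolate oxygen adds to C1 of the aryne, the terminus remote from the C3 benzyloxy group as the distortion of 3-alkoxyarynes requires, so O1–C8a forms and the carbanion of 18 develops at C2 beside the inductively stabilising C–O bond. That carbanion attacks the cis ester carbonyl in a 6-exo-trig acyl substitution and expels ethoxide, forming C4a–C4 and closing the pyranone ring. The closest known reactions are the fluoride-mediated annulation of arynes with salicylate esters to xanthones (O-arylation, then intramolecular acylation of the aryl anion) and the aryne acyl-alkylation of β-keto esters, which begins with C-arylation and is the competing pathway here. No stereocentre is formed, since the racemic α-carbon of 15 becomes sp2. The step needs O- over C-arylation, which the fully substituted benzyloxy-bearing α-carbon and the weakly coordinating caesium counter-ion should favour, and it needs cyclisation to outrun protonation of 18, for which THF (no acidic C–H, unlike MeCN) and the intramolecular six-membered trajectory are chosen; the aryne regiochemistry places the benzyloxy groups at C5 and C7.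

**Step 8**
Reactants: 19 3,5,7-tri-O-benzyl-4'-O-tosylisorhamnetin
Product: 20 4'-O-tosylisorhamnetin (3,5,7-trihydroxy-2-[3-methoxy-4-(tosyloxy)phenyl]-4H-chromen-4-one)
Conditions: H2 (1 atm), 10% Pd/C, THF/MeOH, rt
Reagents that add atoms: none
Why: Heterogeneous hydrogenolysis of the three benzyl ethers; the aryl tosylate, the aryl methyl ether and the tetrasubstituted, vinylogous-ester C2=C3 bond are expected to survive at 1 atm and rt.

**Step 9**
Reactants: 20 4'-O-tosylisorhamnetin
Product: 21 4'-O-tosylisorhamnetin 3,7-bis(hydrogen sulfate)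
Conditions: SO3·pyridine (6 equiv), pyridine, Ar, 45 °C, followed by HPLC; aq. KHCO3 quench, C18 chromatography (handled as the dipotassium salt)
Reagents that add atoms: sulfur trioxide–pyridine complex, O=S(=O)([O-])[n+]1ccccc1
Why: O-Sulfation with a sulfur trioxide–amine complex: the acidic 7-OH and the 3-OH are sulfated, whereas the 5-OH, held in a strong six-membered hydrogen bond to the C4 carbonyl and not ionised in pyridine, is the least reactive hydroxyl of a flavonol and should stay free.

**Step 10**
Reactants: 21 4'-O-tosylisorhamnetin 3,7-bis(hydrogen sulfate)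
Product: 22 isorhamnetin 3,7-di-O-sulfate
Conditions: 1 M aq. KOH (degassed), Ar, 50 °C; AcOH to pH 7, C18/Sephadex LH-20 (dipotassium salt); H+ resin, 0 °C, lyophilise for the free acid
Reagents that add atoms: none
Why: Alkaline S–O cleavage of the aryl tosylate by hydroxide attack at sulfur, helped by the 4'-phenoxide being a good leaving group through conjugation with the pyranone; aryl sulfate monoester anions are stable to base, and working in water avoids formation of an alkylating methyl tosylate.

**Compound list**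
1 | 3,5-bis(benzyloxy)phenol | Oc1cc(OCc2ccccc2)cc(OCc2ccccc2)c1 | starting material
2 | 3,5-bis(benzyloxy)phenyl N-isopropylcarbamate | CC(C)NC(=O)Oc1cc(OCc2ccccc2)cc(OCc2ccccc2)c1 | intermediate
3 | 3,5-bis(benzyloxy)phenyl N-(tert-butyldimethylsilyl)-N-isopropylcarbamate (not isolated) | CC(C)N(C(=O)Oc1cc(OCc2ccccc2)cc(OCc2ccccc2)c1)[Si](C)(C)C(C)(C)C | intermediate
4 | 2-lithio derivative of 3 (not isolated) | CC(C)N(C(=O)Oc1cc(OCc2ccccc2)cc(OCc2ccccc2)c1[Li])[Si](C)(C)C(C)(C)C | intermediate
5 | 3,5-bis(benzyloxy)-2-(trimethylsilyl)phenyl N-(tert-butyldimethylsilyl)-N-isopropylcarbamate (not isolated) | CC(C)N(C(=O)Oc1cc(OCc2ccccc2)cc(OCc2ccccc2)c1[Si](C)(C)C)[Si](C)(C)C(C)(C)C | intermediate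
6 | 3,5-bis(benzyloxy)-2-(trimethylsilyl)phenyl N-isopropylcarbamate | CC(C)NC(=O)Oc1cc(OCc2ccccc2)cc(OCc2ccccc2)c1[Si](C)(C)C | intermediate
7 | 3,5-bis(benzyloxy)-2-(trimethylsilyl)phenol (not isolated) | Oc1cc(OCc2ccccc2)cc(OCc2ccccc2)c1[Si](C)(C)C | intermediate
8 | 3,5-bis(benzyloxy)-2-(trimethylsilyl)phenyl trifluoromethanesulfonate | C[Si](C)(C)c1c(OS(=O)(=O)C(F)(F)F)cc(OCc2ccccc2)cc1OCc1ccccc1 | intermediate
9 | vanillic acid | COc1cc(C(=O)O)ccc1O | starting material
10 | 3-methoxy-4-(tosyloxy)benzoic acid | COc1cc(C(=O)O)ccc1OS(=O)(=O)c1ccc(C)cc1 | intermediate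
11 | 3-methoxy-4-(tosyloxy)benzoyl chloride | COc1cc(C(=O)Cl)ccc1OS(=O)(=O)c1ccc(C)cc1 | intermediate
12 | ethyl benzyloxyacetate | CCOC(=O)COCc1ccccc1 | starting material
13 | lithium enolate of ethyl benzyloxyacetate (not isolated) | [Li+].CCOC([O-])=COCc1ccccc1 | intermediate
14 | lithium enolate of keto ester 15 (not isolated) | [Li+].CCOC(=O)C(OCc1ccccc1)=C([O-])c1ccc(OS(=O)(=O)c2ccc(C)cc2)c(OC)c1 | intermediate
15 | ethyl 2-(benzyloxy)-3-[3-methoxy-4-(tosyloxy)phenyl]-3-oxopropanoate (racemic) | CCOC(=O)C(OCc1ccccc1)C(=O)c1ccc(OS(=O)(=O)c2ccc(C)cc2)c(OC)c1 | intermediate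
16 | caesium enolate of 15, U-shaped with O− cis to the ester (not isolated) | [Cs+].CCOC(=O)/C(OCc1ccccc1)=C(\[O-])c1ccc(OS(=O)(=O)c2ccc(C)cc2)c(OC)c1 | intermediate
17 | 3,5-bis(benzyloxy)benzyne (not isolated) | C1#CC=C(OCc2ccccc2)C=C1OCc1ccccc1 | intermediate
18 | O-arylated enol ether aryl anion, caesium salt, aryloxy cis to the ester (not isolated) | [Cs+].CCOC(=O)/C(OCc1ccccc1)=C(\Oc1cc(OCc2ccccc2)cc(OCc2ccccc2)[c-]1)c1ccc(OS(=O)(=O)c2ccc(C)cc2)c(OC)c1 | intermediate
19 | 3,5,7-tri-O-benzyl-4'-O-tosylisorhamnetin | COc1cc(-c2oc3cc(OCc4ccccc4)cc(OCc4ccccc4)c3c(=O)c2OCc2ccccc2)ccc1OS(=O)(=O)c1ccc(C)cc1 | intermediate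
20 | 4'-O-tosylisorhamnetin | COc1cc(-c2oc3cc(O)cc(O)c3c(=O)c2O)ccc1OS(=O)(=O)c1ccc(C)cc1 | intermediate
21 | 4'-O-tosylisorhamnetin 3,7-bis(hydrogen sulfate) | COc1cc(-c2oc3cc(OS(=O)(=O)O)cc(O)c3c(=O)c2OS(=O)(=O)O)ccc1OS(=O)(=O)c1ccc(C)cc1 | intermediate
22 | isorhamnetin 3,7-di-O-sulfate | COc1cc(-c2oc3cc(OS(=O)(=O)O)cc(O)c3c(=O)c2OS(=O)(=O)O)ccc1O | target

**Step count**
Total steps: 10. Longest linear sequence: 7 steps (1→2→3→7→8→9→10, or equally 4→5→6→7→8→9→10).

**Steps most likely to fail**

1. Step 7 (proposed new method). The ambident enolate may be arylated at carbon, after which the aryl anion attacks the ketone and the aroyl group migrates (acyl-alkylation). Alternatively the O-arylated aryl anion may be protonated before it reaches the ester. Fallback by known chemistry (Baker–Venkataraman route), setting out from carbamate 2 and acid chloride 11 and returning at 19: the aryllithium 4, generated from 2 as in step 2, would be quenched with 2-(benzyloxy)-N-methoxy-N-methylacetamide instead of TMSCl and worked up with aqueous HCl to give 3,5-bis(benzyloxy)-2-[(benzyloxy)acetyl]phenyl N-isopropylcarbamate F1. DBU/Et2NH in MeCN would cleave the carbamate to 2-(benzyloxy)-1-[2,4-bis(benzyloxy)-6-hydroxyphenyl]ethan-1-one F2. Acylation of F2 with 11 (pyridine, DMAP) would give 3,5-bis(benzyloxy)-2-[(benzyloxy)acetyl]phenyl 3-methoxy-4-(tosyloxy)benzoate F3. Baker–Venkataraman rearrangement (LiHMDS, THF, −20 °C) would give 2-(benzyloxy)-1-[2,4-bis(benzyloxy)-6-hydroxyphenyl]-3-[3-methoxy-4-(tosyloxy)phenyl]propane-1,3-dione F4, and cyclodehydration (NaOAc, AcOH, 100 °C) would close the pyranone to 19.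

2. Step 9. Sulfation may stop short at the hydrogen-bonded 3-hydroxyl or run on to O5, leaving an anionic mixture that is hard to separate. Fallback through protected sulfate diesters, setting out from 20 and returning at 21: 20 would be treated with 2,2,2-trichloroethyl chlorosulfate (2.3 equiv), Et3N and DMAP in THF at 0 °C to give the neutral 4'-O-tosylisorhamnetin 3,7-bis(2,2,2-trichloroethyl sulfate) F5. F5 can be purified on silica to remove under-, over- and mis-sulfated material. Zn dust and ammonium formate in MeOH at rt would then remove both trichloroethyl groups reductively to give 21.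

3. Step 10. S–O cleavage may be slow on the polyanionic substrate, so that hydroxide opening of the pyranone ring or loss of sulfate competes. Fallback by exchanging the 4'-protecting group before sulfation, setting out from 19 and returning at 22: the tosylate would be cleaved while no sulfate is present (KOH, aq. dioxane, 80 °C) to give 3,5,7-tri-O-benzylisorhamnetin F6. Pivaloyl chloride/pyridine would give 3,5,7-tri-O-benzyl-4'-O-pivaloylisorhamnetin F7. Hydrogenolysis as in step 8 would give 4'-O-pivaloylisorhamnetin F8, and sulfation as in step 9 would give 4'-O-pivaloylisorhamnetin 3,7-bis(hydrogen sulfate) F9. Aqueous methylamine in MeOH at rt would then remove the aryl pivalate by aminolysis, under far milder conditions than tosylate hydrolysis, to give 22.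

**Further compounds**
F1 | step 7 | 3,5-bis(benzyloxy)-2-[(benzyloxy)acetyl]phenyl N-isopropylcarbamate | CC(C)NC(=O)Oc1cc(OCc2ccccc2)cc(OCc2ccccc2)c1C(=O)COCc1ccccc1
F2 | step 7 | 2-(benzyloxy)-1-[2,4-bis(benzyloxy)-6-hydroxyphenyl]ethan-1-one | Oc1cc(OCc2ccccc2)cc(OCc2ccccc2)c1C(=O)COCc1ccccc1
F3 | step 7 | 3,5-bis(benzyloxy)-2-[(benzyloxy)acetyl]phenyl 3-methoxy-4-(tosyloxy)benzoate | COc1cc(C(=O)Oc2cc(OCc3ccccc3)cc(OCc3ccccc3)c2C(=O)COCc2ccccc2)ccc1OS(=O)(=O)c1ccc(C)cc1
F4 | step 7 | 2-(benzyloxy)-1-[2,4-bis(benzyloxy)-6-hydroxyphenyl]-3-[3-methoxy-4-(tosyloxy)phenyl]propane-1,3-dione (racemic) | COc1cc(C(=O)C(OCc2ccccc2)C(=O)c2c(O)cc(OCc3ccccc3)cc2OCc2ccccc2)ccc1OS(=O)(=O)c1ccc(C)cc1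
F5 | step 9 | 4'-O-tosylisorhamnetin 3,7-bis(2,2,2-trichloroethyl sulfate) | COc1cc(-c2oc3cc(OS(=O)(=O)OCC(Cl)(Cl)Cl)cc(O)c3c(=O)c2OS(=O)(=O)OCC(Cl)(Cl)Cl)ccc1OS(=O)(=O)c1ccc(C)cc1
F6 | step 10 | 3,5,7-tri-O-benzylisorhamnetin | COc1cc(-c2oc3cc(OCc4ccccc4)cc(OCc4ccccc4)c3c(=O)c2OCc2ccccc2)ccc1O
F7 | step 10 | 3,5,7-tri-O-benzyl-4'-O-pivaloylisorhamnetin | COc1cc(-c2oc3cc(OCc4ccccc4)cc(OCc4ccccc4)c3c(=O)c2OCc2ccccc2)ccc1OC(=O)C(C)(C)C
F8 | step 10 | 4'-O-pivaloylisorhamnetin | COc1cc(-c2oc3cc(O)cc(O)c3c(=O)c2O)ccc1OC(=O)C(C)(C)C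
F9 | step 10 | 4'-O-pivaloylisorhamnetin 3,7-bis(hydrogen sulfate) | COc1cc(-c2oc3cc(OS(=O)(=O)O)cc(O)c3c(=O)c2OS(=O)(=O)O)ccc1OC(=O)C(C)(C)C
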